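**Retrosynthetic overview**
- The target comes from its 2-ketone by hydride delivery to the α face. The 2-ketone comes from 4β,6α,10α-trihydroxydauc-8-en-2-one by double angeloylation, so no protecting groups are needed.
- The seven-membered ring is formed second, through C1–C10 (farnesyl C7 attacking C1). The C1=C2 enol, made by a 1,3-hydrogen shift in an allylic alcohol, adds to the Z-enal masked as a lactol.
- The C15 chain is built by joining a C10 aldehyde to a C5 bromo-senecioate. This gives a dihydropyranone that fixes C6 and the Z alkene.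
- The five-membered ring is formed first, through C4–C5 (farnesyl C10–C6). An allylcopper made from the myrcene diene adds to the isopropyl ketone.
- The ketone comes from β-myrcene through its epoxide, by a C10-to-C11 1,2-hydride shift that leaves the oxygen on the future C4.

**Assumption:** daucane numbering is used for all intermediates (C1 quaternary, C2 and C4 carbinols, C5 ring-fusion CH, C6 and C10 ester carbons); the cyclase is taken to join farnesyl C1–C7 and C6–C10 with a C10-to-C11 hydride shift; (R,R)-Ph-BPE is taken to give the 4R,5S series (otherwise its mirror image is used).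

**Step 1**
Reactants: 1 β-myrcene
Product: 2 myrcene 6,7-epoxide (racemic 2,2-dimethyl-3-(3-methylidenepent-4-en-1-yl)oxirane)
Conditions: mCPBA (1.0 equiv), CH2Cl2, 0 °C
Reagents that add atoms: mCPBA, OOC(=O)c1cccc(Cl)c1
Why: Prilezhaev epoxidation selects the electron-rich trisubstituted alkene over the conjugated diene, and the new stereocentre is erased in step 2.

**Step 2**
Reactants: 2 myrcene 6,7-epoxide
Product: 3 2-methyl-6-methylideneoct-7-en-3-one
Conditions: Er(OTf)3 (1 mol %), CH2Cl2, rt
Reagents that add atoms: none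
Why: In this Meinwald rearrangement the tertiary C–O bond ionises and a 1,2-hydride shift gives the isopropyl ketone, as in the limonene oxide to dihydrocarvone reaction type.

**Step 3**
Reactants: 3 2-methyl-6-methylideneoct-7-en-3-one
Product: 5 (1R,2S)-2-(hydroxymethyl)-3-methylidene-1-(propan-2-yl)cyclopentan-1-ol, via O,C-bis(pinacolboryl) cyclisation product 4 (not isolated)
Conditions: CuCl (5 mol %), (R,R)-Ph-BPE (6 mol %), NaOtBu (10 mol %), B2pin2 (1.1 equiv), THF, 0 °C to rt; then 30% H2O2, pH 7 phosphate buffer, 0 °C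
Reagents that add atoms: bis(pinacolato)diboron, CC1(C)OB(OC1(C)C)B2OC(C)(C)C(C)(C)O2; hydrogen peroxide, OO
Why: Proposed new method: borocupration of the vinyl group places boron on the terminal carbon and gives a 2-substituted allylcopper that adds through its γ carbon to the tethered ketone in a closed six-membered transition state (copper-catalysed borylative allylation of ketones with isoprene-type dienes, known intermolecularly and made intramolecular here); the ligand sets the absolute sense, and the isopropyl group lies anti to the CH2B arm, so CH2OH and 4-OH end up cis (4β-OH, 5α-H).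

**Step 4**
Reactants: 5 (1R,2S)-2-(hydroxymethyl)-3-methylidene-1-(propan-2-yl)cyclopentan-1-ol
Product: 6 (1R,2R)-2-hydroxy-5-methylidene-2-(propan-2-yl)cyclopentane-1-carbaldehyde
Conditions: [Cu(MeCN)4]OTf (5 mol %), 2,2′-bipyridine, TEMPO, N-methylimidazole, MeCN, air, rt; used crude
Reagents that add atoms: none
Why: Copper/nitroxyl aerobic oxidation converts only the primary alcohol, and its near-neutral conditions avoid epimerisation, alkene migration and retro-aldol of the β-hydroxy aldehyde.

**Step 5**
Reactants: 6 (1R,2R)-2-hydroxy-5-methylidene-2-(propan-2-yl)cyclopentane-1-carbaldehyde; 7 ethyl 4-bromo-3-methylbut-2-enoate (E/Z mixture)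
Product: 9 (6S)-6-[(1S,2R)-2-hydroxy-5-methylidene-2-(propan-2-yl)cyclopentyl]-4-methyl-5,6-dihydro-2H-pyran-2-one, via zinc alkoxide of the (2Z,5S)-hydroxy ester 8 (not isolated)
Conditions: activated Zn (3 equiv), 7 (2.5 equiv), THF, 40 °C; aq NH4Cl
Reagents that add atoms: ethyl 4-bromo-3-methylbut-2-enoate (7), CCOC(=O)C=C(C)CBr
Why: In this vinylogous Reformatsky reaction the zinc dienolate ends at the γ-adduct, which lactonises and locks the Z alkene, and zinc chelation of the 4-alkoxide with the aldehyde oxygen exposes the face away from C1=CH2, giving 6S.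

**Step 6**
Reactants: 9 (6S)-dihydropyranone
Product: 10 (6S)-6-[(1S,2R)-2,4-dihydroxy-5-methylidene-2-(propan-2-yl)cyclopentyl]-4-methyl-5,6-dihydro-2H-pyran-2-one (C2 epimers)
Conditions: SeO2 (0.3 equiv), tBuOOH (2 equiv), CH2Cl2, 0 °C to rt
Reagents that add atoms: tert-butyl hydroperoxide, CC(C)(C)OO
Why: Riley-type allylic hydroxylation (ene reaction followed by a 2,3-shift) attacks the ring CH2 next to the 1,1-disubstituted alkene in preference to the tertiary C5–H and the electron-poor lactone alkene, and the C2 configuration does not matter because it is erased in step 8.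

**Step 7**
Reactants: 10 allylic alcohol lactone
Product: 11 lactol (6S)-6-[(1S,2R)-2,4-dihydroxy-5-methylidene-2-(propan-2-yl)cyclopentyl]-4-methyl-5,6-dihydro-2H-pyran-2-ol (anomers)
Conditions: DIBAL-H (3.3 equiv), CH2Cl2, −78 °C; aqueous work-up
Reagents that add atoms: none
Why: Partial lactone reduction stops at the stable aluminium hemiacetal, and the lactol is the masked (Z)-δ-hydroxy enal.

**Step 8**
Reactants: 11 lactol
Product: 13 4β,6α,10α-trihydroxydauc-8-en-2-one, via open-chain enol enal 12 (not isolated)
Conditions: NiCl2(dppe) (5 mol %), LiBHEt3 (5 mol %), THF, rt; then MgBr2·OEt2 (1.5 equiv), iPr2NEt (0.3 equiv), THF (0.005 M), 25 to 40 °C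
Reagents that add atoms: none
Why: Proposed new method: a nickel-hydride 1,3-hydrogen shift turns the 2-methylidene allylic alcohol into the tetrasubstituted C1=C2 enol and creates the angular methyl (tandem allylic alcohol isomerisation–aldol reaction type, known intermolecularly), the enol adds 1,2 to the enal released from the lactol, and because the magnesium-mediated aldol is reversible the ring fusion is set thermodynamically: in the cis-fused adduct methyl and isopropyl are syn-1,3, so that adduct reopens, while the trans-fused chelate holding O2, O10 and O6 on magnesium (1β-Me, 10α-OH) accumulates.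

**Step 9**
Reactants: 13 4β,6α,10α-trihydroxydauc-8-en-2-one; 14 angelic acid
Product: 16 6α,10α-bis(angeloyloxy)-4β-hydroxydauc-8-en-2-one, via angelic 2,4,6-trichlorobenzoic anhydride 15 (not isolated)
Conditions: 14 (6 equiv), 2,4,6-trichlorobenzoyl chloride, Et3N, toluene, rt; then 13, 75 °C, no DMAP
Reagents that add atoms: angelic acid (14), C/C=C(/C)C(=O)O
Why: Yamaguchi-type mixed-anhydride esterification without a nucleophilic catalyst acylates both secondary alcohols without angelate-to-tiglate isomerisation and leaves the tertiary 4-OH free.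

**Step 10**
Reactants: 16 6α,10α-bis(angeloyloxy)-4β-hydroxydauc-8-en-2-one
Product: 17 6α,10α-bis(angeloyloxy)dauc-8-ene-2β,4β-diol (1R,2R,4R,5S,6S,10R)
Conditions: NaBH4, MeOH–CH2Cl2, −40 °C
Reagents that add atoms: none
Why: Borohydride attacks the cyclopentanone from the α face, opposite the pseudo-axial angular methyl (the steroid 17-ketone model), which gives the 2β-alcohol, and the hindered enoate esters are untouched.

**Compound list**
1 | β-myrcene | C=CC(=C)CCC=C(C)C | starting material
2 | myrcene 6,7-epoxide (racemic) | C=CC(=C)CCC1OC1(C)C | intermediate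
3 | 2-methyl-6-methylideneoct-7-en-3-one | C=CC(=C)CCC(=O)C(C)C | intermediate
4 | O,C-bis(pinacolboryl) cyclisation product | C=C1CC[C@@](OB2OC(C)(C)C(C)(C)O2)(C(C)C)[C@@H]1CB3OC(C)(C)C(C)(C)O3 | intermediate
5 | (1R,2S)-2-(hydroxymethyl)-3-methylidene-1-(propan-2-yl)cyclopentan-1-ol | C=C1CC[C@@](O)(C(C)C)[C@@H]1CO | intermediate
6 | (1R,2R)-2-hydroxy-5-methylidene-2-(propan-2-yl)cyclopentane-1-carbaldehyde | C=C1CC[C@@](O)(C(C)C)[C@@H]1C=O | intermediate
7 | ethyl 4-bromo-3-methylbut-2-enoate (E/Z) | CCOC(=O)C=C(C)CBr | starting material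
8 | (2Z,5S)-hydroxy ester (formed as zinc alkoxide, drawn as alcohol) | CCOC(=O)/C=C(C)\C[C@H](O)[C@@H]1C(=C)CC[C@@]1(O)C(C)C | intermediate
9 | (6S)-dihydropyranone | O=C1C=C(C)C[C@H](O1)[C@@H]2C(=C)CC[C@@]2(O)C(C)C | intermediate
10 | C2-hydroxylated lactone (C2 epimers) | O=C1C=C(C)C[C@H](O1)[C@@H]2C(=C)C(O)C[C@@]2(O)C(C)C | intermediate
11 | lactol (anomers, C2 epimers) | OC1C=C(C)C[C@H](O1)[C@@H]2C(=C)C(O)C[C@@]2(O)C(C)C | intermediate
12 | open-chain enol enal | O=C/C=C(C)\C[C@H](O)[C@@H]1C(C)=C(O)C[C@@]1(O)C(C)C | intermediate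
13 | 4β,6α,10α-trihydroxydauc-8-en-2-one | O[C@H]1CC(C)=C[C@@H](O)[C@@]2(C)C(=O)C[C@@](O)(C(C)C)[C@H]12 | intermediate
14 | angelic acid | C/C=C(/C)C(=O)O | starting material
15 | angelic 2,4,6-trichlorobenzoic anhydride | C/C=C(/C)C(=O)OC(=O)c1c(Cl)cc(Cl)cc1Cl | intermediate
16 | 6α,10α-bis(angeloyloxy)-4β-hydroxydauc-8-en-2-one | C/C=C(/C)C(=O)O[C@H]1CC(C)=C[C@@H](OC(=O)/C(C)=C\C)[C@@]2(C)C(=O)C[C@@](O)(C(C)C)[C@H]12 | intermediate
17 | CNP0249167.2 | C/C=C(/C)C(=O)O[C@H]1CC(C)=C[C@@H](OC(=O)/C(C)=C\C)[C@@]2(C)[C@H](O)C[C@@](O)(C(C)C)[C@H]12 | target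

**Total steps:** 10. **Longest linear sequence:** 10 (1 to 17).

**Steps most likely to fail**

Step 8 is the weakest step.
- Kinetic attack at C1 favours the cis-fused ring, so the trans fusion depends entirely on reversibility of the aldol.
- The enol may tautomerise to the ketone before the slow seven-membered closure takes place.
- Enolisation towards C3 can expel the 4-OH.

The fallback uses a preformed, regiodefined enolate instead of a catalytic enol. It starts from 10.
- TESOTf and 2,6-lutidine give the bis(triethylsilyl) ether F1.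
- RuHCl(CO)(PPh3)3 in toluene moves the exocyclic alkene into the ring and gives the tetrasubstituted silyl enol ether F2.
- DIBAL-H gives the lactol F3.
- Anhydrous fluoride (TASF) releases the C1 enolate, which closes and equilibrates to the 4-O-triethylsilyl keto diol F4.
- HF·pyridine then returns the route to 13.

Step 3 carries three risks. The allylcopper may close through the CH2 terminus, it may be protonated, or the enantioselectivity may be low. The fallback separates boron delivery from ring closure and starts from 3. Pt(dba)3-catalysed 1,4-diboration gives the (Z)-1,4-bis(boronate) F5. Only its CH2B–C(R)=CH allylboronate unit can reach the ketone. A chiral phosphoric acid, TRIP of the appropriate handedness, then promotes the intramolecular allylboration, which returns the route to 4.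

In step 5 the β-hydroxy, β,γ-unsaturated aldehyde may isomerise or undergo retro-aldol on the basic zinc alkoxide, and the chelation control at C6 may be poor. The fallback is a Lewis-acid cyclocondensation and starts from 6. 1-Methoxy-3-methyl-1-(trimethylsilyloxy)buta-1,3-diene with Eu(fod)3 gives the hetero-Diels–Alder orthoester-type adduct F6. Mild acid collapses F6 to 9.

**Further compounds**
F1 | step 8 | bis(triethylsilyl) ether of 10 | O=C1C=C(C)C[C@H](O1)[C@@H]2C(=C)C(O[Si](CC)(CC)CC)C[C@@]2(O[Si](CC)(CC)CC)C(C)C
F2 | step 8 | tetrasubstituted silyl enol ether lactone | O=C1C=C(C)C[C@H](O1)[C@@H]2C(C)=C(O[Si](CC)(CC)CC)C[C@@]2(O[Si](CC)(CC)CC)C(C)C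
F3 | step 8 | silyl enol ether lactol | OC1C=C(C)C[C@H](O1)[C@@H]2C(C)=C(O[Si](CC)(CC)CC)C[C@@]2(O[Si](CC)(CC)CC)C(C)C
F4 | step 8 | 4-O-triethylsilyl-6α,10α-dihydroxydauc-8-en-2-one | O[C@H]1CC(C)=C[C@@H](O)[C@@]2(C)C(=O)C[C@@](O[Si](CC)(CC)CC)(C(C)C)[C@H]12
F5 | step 3 | (Z)-1,4-bis(pinacolboryl) adduct of 3 | CC(C)C(=O)CC/C(CB1OC(C)(C)C(C)(C)O1)=C/CB2OC(C)(C)C(C)(C)O2
F6 | step 5 | 2-methoxy-2-(trimethylsilyloxy)dihydropyran cycloadduct | COC1(O[Si](C)(C)C)C=C(C)C[C@H](O1)[C@@H]2C(=C)CC[C@@]2(O)C(C)C
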